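The readings are simulated on assumed constants.

Summer kept its charge together longer than dusk or spring did, and summer repeats north's charges, so I read the fed flasks off north's own curve.

| flask | substrate | partner | protic impurity | remark | time |
|---|---|---|---|---|---|
| north | 20 mM | 2.5 equiv | 10 mM | run made earlier |  |
| north-west | 20 mM | 2.5 equiv | 15 mM | run made earlier |  |
| dusk | 20 mM | 2.50 equiv (fed, over 5.0 h) | 10.0 mM | all else is in the flask from the start; the feed brings no volume worth counting | 8.0 h |
| summer | 20 mM | 2.50 equiv | 10.0 mM | everything together at the start | 8.0 h |
| spring | 20 mM (fed, over 5.0 h) | 2.50 equiv | 10.0 mM | all else is in the flask from the start; the feed brings no volume worth counting | 8.0 h |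

north run (percent of the substrate charged)

| time / h | second isomer / % | target / % |
|---|---|---|
| 2.00 | 14.9 | 8.5 |
| 4.00 | 25.0 | 13.4 |
| 6.00 | 31.1 | 17.9 |
| 8.00 | 33.4 | 21.2 |

north-west run (percent of the substrate charged)

| time / min | second isomer / % | target / % |
|---|---|---|
| 25.0 | 4.4 | 2.6 |
| 50.0 | 8.1 | 5.7 |
| 80.0 | 11.4 | 9.5 |
| 90.0 | 13.6 | 7.9 |

(readings scatter by 1 percentage point)



- the flask that comes out highest in amount of second isomer, in percent of the substrate charged; "all alike" if 1.5 percentage points covers them all (dusk / summer / spring / all alike)
- amount of second isomer at the end, in percent of the substrate charged, dusk
- amount of second isomer at the end, in percent of the substrate charged, summer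
- amount of second isomer at the end, in percent of the substrate charged, spring

I carried the north-equivalent time, 5.50 h: the mean hours that substrate and partner share, scaled by charged partner over north's partner. It assumes that substrate is lost at a rate proportional to c(partner), pseudo-first-order in substrate at any given c(partner). North and north-west cannot test this, since both stood at 2.5 equiv of partner.

For the fed flasks, the bound from above was north's reading of 33.4% at 8.00 h, which was also my figure for summer. From below stood 19.9%, north at 3.00 h, as if the charge met at the end of the feed. In dusk each portion of substrate met the same partner-hours, so I read north at 5.50 h: 29.6%. In spring the portions differed in age, so I averaged north's chords across those ages and got 28.6%, lower than dusk. Each reading carried 1 percentage point of scatter, yet my figure for summer stayed highest.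

The forecast named summer, with 30% for dusk, 34.5% for summer and 24% for spring, holding that “slow substrate feed clearly cuts second isomer, and slow partner feed mainly loses conversion”. Its spring lay inside my wide bracket but below my tightened figure.

The simulation gave summer highest, at 34.7%, with dusk at 29.5% and spring at 28.3%.

    substrate + partner → isomer of the product (k = 1.30 M⁻¹ h⁻¹)
    substrate + partner → second isomer (k = 2.30 M⁻¹ h⁻¹)
    substrate + partner → target (k = 1.40 M⁻¹ h⁻¹)
    partner + protic impurity → quenched reagent (k = 4.80 M⁻¹ h⁻¹)

Dusk, at 5.50 h on north's clock, ended with 36% of its substrate left against summer's 25%. A neighbour of summer, charged with 8.0 mM of substrate at the same equivalents, had proportionally less partner, and its north-equivalent time was 3.20 h. North's curve there read 21.0%. That neighbour gave 21.0% of second isomer, with 54% of its substrate left.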